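## Retrosynthetic overview

1. Enabling feature: the four contiguous oxygen-bearing carbons of the quinone ring, C1(=O)–C2(OMe)=C3(OMe)–C4(=O), map onto the four carbons of dimethyl squarate. The remaining edge, C5(chroman-3-yl)=C6(H), maps onto a terminal alkyne, and because the two OMe-bearing carbons are equivalent no regiochemical question arises.
2. Quinone ring (closed last) ⇒ 4-alkynyl-4-hydroxycyclobutenone 13 by thermal ring expansion, with the four-membered ring as a temporary ring ⇒ lithium acetylide 12 + dimethyl squarate 11.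
3. Acetylide 12 ⇒ dibromoalkene 10 ⇒ aldehyde 9 ⇒ (R)-chroman-3-carboxylic acid 7. The only stereocentre (C3) comes from asymmetric hydrogenation of 2H-chromene-3-carboxylic acid 6.
4. Pyran ring of 6 ⇒ salicylaldehyde 3 + acrylonitrile 4, and 3 ⇒ 2,3,4-trimethoxybenzaldehyde 1 (Dakin oxidation, ortho-formylation).
5. Ring order: benzene ring (bought) → pyran ring (step 3) → quinone ring (step 10).

Key step: step 10

Assumption: the (S)-configured H8-BINAP ligand is taken to deliver the (3R)-acid 7, by analogy with tiglic and (E)-2-alkylcinnamic acids, where it hydrogenates the corresponding alkene face. If the sense proves opposite, the equally available (R)-ligand is used and nothing else changes.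

## Route

Step 1
Reactants: 1 2,3,4-trimethoxybenzaldehyde
Product: 2 2,3,4-trimethoxyphenol
Conditions: 30% aq H2O2, cat. H2SO4, MeOH, rt
Reagents that add atoms: hydrogen peroxide, OO
Why: Acid-catalysed Dakin (Baeyer–Villiger-type) oxidation, in which the aryl group carrying ortho and para methoxy donors migrates to oxygen and the aryl formate is cleaved in situ.

Step 2
Reactants: 2 2,3,4-trimethoxyphenol
Product: 3 2-hydroxy-3,4,5-trimethoxybenzaldehyde
Conditions: MgCl2, Et3N, (CH2O)n, MeCN, reflux; then 1 M HCl
Reagents that add atoms: paraformaldehyde (as formaldehyde), C=O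
Why: Casnati–Skattebøl ortho-formylation, in which the magnesium phenoxide delivers formaldehyde to the only free ortho position and a second formaldehyde oxidises the benzylic alkoxide to the aldehyde.

Step 3
Reactants: 3 2-hydroxy-3,4,5-trimethoxybenzaldehyde; 4 acrylonitrile
Product: 5 6,7,8-trimethoxy-2H-chromene-3-carbonitrile
Conditions: DABCO (0.3 equiv), neat 4 (excess), reflux
Reagents that add atoms: none
Why: DABCO-mediated Baylis–Hillman/oxa-Michael annulation of a salicylaldehyde with loss of water, well known for 3-methoxy- and 4-methoxysalicylaldehydes, closes the pyran ring.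

Step 4
Reactants: 5 6,7,8-trimethoxy-2H-chromene-3-carbonitrile
Product: 6 6,7,8-trimethoxy-2H-chromene-3-carboxylic acid
Conditions: 10% aq NaOH, reflux; then conc. HCl to pH 1
Reagents that add atoms: water, O; sodium hydroxide, [Na+].[OH-]
Why: Basic nitrile hydrolysis, the standard follow-up of the chromene-nitrile annulation, which the aryl methyl ethers and the ring ether tolerate.

Step 5
Reactants: 6 6,7,8-trimethoxy-2H-chromene-3-carboxylic acid
Product: 7 (3R)-6,7,8-trimethoxychroman-3-carboxylic acid
Conditions: Ru(OAc)2[(S)-H8-BINAP] (1 mol %), H2 (5 bar), MeOH, 25 °C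
Reagents that add atoms: none
Why: Carboxylate-directed Noyori asymmetric hydrogenation of a trisubstituted α,β-unsaturated acid (a cyclic analogue of (E)-2-alkylcinnamic acids), in which the chiral Ru–diphosphine pocket selects the alkene face and so sets C3 as R.

Step 6
Reactants: 7 (3R)-6,7,8-trimethoxychroman-3-carboxylic acid
Product: 8 [(3S)-6,7,8-trimethoxychroman-3-yl]methanol
Conditions: BH3·THF, THF, 0 °C → rt; then H2O
Reagents that add atoms: none
Why: Chemoselective borane reduction of the acid through its acyloxyborane, run without base so that C3 is untouched (the descriptor changes to S only through CIP ranking).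

Step 7
Reactants: 8 [(3S)-6,7,8-trimethoxychroman-3-yl]methanol
Product: 9 (3R)-6,7,8-trimethoxychroman-3-carbaldehyde
Conditions: Dess–Martin periodinane, CH2Cl2, 0 °C → rt; used at once
Reagents that add atoms: none
Why: Dess–Martin oxidation, chosen because it is base-free and should avoid enolisation of the α-stereocentre and retro-oxa-Michael opening of the β-aryloxy aldehyde.

Step 8
Reactants: 9 (3R)-6,7,8-trimethoxychroman-3-carbaldehyde
Product: 10 (3S)-3-(2,2-dibromoethenyl)-6,7,8-trimethoxychroman
Conditions: CBr4, PPh3, Zn dust, CH2Cl2, rt (ylide pre-formed); then 9, 0 °C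
Reagents that add atoms: carbon tetrabromide, BrC(Br)(Br)Br
Why: Ramirez/Corey–Fuchs dibromoolefination with pre-formed Ph3P=CBr2, a non-basic Wittig-type reaction that should outrun enolisation of 9.

Step 9
Reactants: 10 (3S)-3-(2,2-dibromoethenyl)-6,7,8-trimethoxychroman; 11 dimethyl squarate (3,4-dimethoxycyclobut-3-ene-1,2-dione)
Product: 13 4-hydroxy-2,3-dimethoxy-4-{[(3S)-6,7,8-trimethoxychroman-3-yl]ethynyl}cyclobut-2-en-1-one (both carbinol epimers), via lithium [(3S)-6,7,8-trimethoxychroman-3-yl]acetylide 12 (not isolated)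
Conditions: n-BuLi (2.0 equiv), THF, −78 → 0 °C; cannulated into 11, THF, −78 °C; sat. aq NH4Cl
Reagents that add atoms: none
Why: The second stage of the Corey–Fuchs reaction (Br/Li exchange, Fritsch–Buttenberg–Wiechell shift, deprotonation) gives acetylide 12, which adds 1,2 to one of the two equivalent squarate carbonyls, and the new carbinol centre is uncontrolled and needs no control because step 10 erases it.

Step 10
Reactants: 13 4-hydroxy-2,3-dimethoxy-4-{[(3S)-6,7,8-trimethoxychroman-3-yl]ethynyl}cyclobut-2-en-1-one
Product: 16 abruquinone B, 2,3-dimethoxy-5-[(3S)-6,7,8-trimethoxychroman-3-yl]cyclohexa-2,5-diene-1,4-dione, via (3Z)-4-hydroxy-2,3-dimethoxy-6-[(3S)-6,7,8-trimethoxychroman-3-yl]hexa-1,3-dien-5-yn-1-one (enynylketene) 14 (not isolated), via 4-hydroxy-2,3-dimethoxy-6-[(3S)-6,7,8-trimethoxychroman-3-yl]phenoxyl-5-yl diradical 15 (not isolated)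
Conditions: p-xylene (0.02 M, degassed), reflux (138 °C), Ar
Reagents that add atoms: none
Why: Moore rearrangement: conrotatory 4π electrocyclic opening of the C1–C4 bond of the cyclobutenone, with the hydroxyl donor rotating outward, gives the (Z)-enynylketene 14 with the alkyne held next to the ketene carbon. The ketene carbon then bonds to the distal alkyne carbon (six-membered, endo-type closure) to give the aromatic phenoxyl/aryl σ-diradical 15, and net transfer of the hydroxyl hydrogen to the aryl radical centre gives the quinone at its final oxidation level without any oxidant or protecting group. The closest known reaction type is exactly this conversion of dimethyl squarate–alkynyllithium adducts bearing alkyl-substituted alkynes into 5-alkyl-2,3-dimethoxy-1,4-benzoquinones. No new stereocentre is formed: the uncontrolled carbinol carbon of 13 becomes a planar quinone carbonyl, so both epimers converge on one product, and chroman C3, a non-acidic propargylic CH in 13, is not touched under neutral conditions. The selectivity needed is six- over five-membered closure (alkylidenecyclopentenedione path), and it is secured by the secondary alkyl substituent on the alkyne, which gives no stabilisation to the exocyclic vinyl radical of the five-ring path. The chroman also offers no hydrogen at a 1,5-distance from the aryl radical (those positions are O1 and C4a), so the diradical has no easy internal escape.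

## Compound list

1 | 2,3,4-trimethoxybenzaldehyde | COc1ccc(C=O)c(OC)c1OC | starting material
2 | 2,3,4-trimethoxyphenol | COc1ccc(O)c(OC)c1OC | intermediate
3 | 2-hydroxy-3,4,5-trimethoxybenzaldehyde | COc1cc(C=O)c(O)c(OC)c1OC | intermediate
4 | acrylonitrile | C=CC#N | starting material
5 | 6,7,8-trimethoxy-2H-chromene-3-carbonitrile | N#CC1=Cc2cc(OC)c(OC)c(OC)c2OC1 | intermediate
6 | 6,7,8-trimethoxy-2H-chromene-3-carboxylic acid | OC(=O)C1=Cc2cc(OC)c(OC)c(OC)c2OC1 | intermediate
7 | (3R)-6,7,8-trimethoxychroman-3-carboxylic acid | OC(=O)[C@H]1COc2c(cc(OC)c(OC)c2OC)C1 | intermediate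
8 | [(3S)-6,7,8-trimethoxychroman-3-yl]methanol | OC[C@H]1COc2c(cc(OC)c(OC)c2OC)C1 | intermediate
9 | (3R)-6,7,8-trimethoxychroman-3-carbaldehyde | O=C[C@H]1COc2c(cc(OC)c(OC)c2OC)C1 | intermediate
10 | (3S)-3-(2,2-dibromoethenyl)-6,7,8-trimethoxychroman | BrC(Br)=C[C@H]1COc2c(cc(OC)c(OC)c2OC)C1 | intermediate
11 | dimethyl squarate (3,4-dimethoxycyclobut-3-ene-1,2-dione) | COC1=C(OC)C(=O)C1=O | starting material
12 | lithium [(3S)-6,7,8-trimethoxychroman-3-yl]acetylide | [Li]C#C[C@H]1COc2c(cc(OC)c(OC)c2OC)C1 | intermediate
13 | 4-hydroxy-2,3-dimethoxy-4-{[(3S)-6,7,8-trimethoxychroman-3-yl]ethynyl}cyclobut-2-en-1-one, both carbinol epimers | COC1=C(OC)C(O)(C#C[C@H]2COc3c(cc(OC)c(OC)c3OC)C2)C1=O | intermediate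
14 | (3Z)-4-hydroxy-2,3-dimethoxy-6-[(3S)-6,7,8-trimethoxychroman-3-yl]hexa-1,3-dien-5-yn-1-one (enynylketene) | O=C=C(OC)/C(OC)=C(/O)C#C[C@H]1COc2c(cc(OC)c(OC)c2OC)C1 | intermediate
15 | 4-hydroxy-2,3-dimethoxy-6-[(3S)-6,7,8-trimethoxychroman-3-yl]phenoxyl-5-yl diradical | COc1c(OC)c(O)[c]c([C@H]2COc3c(cc(OC)c(OC)c3OC)C2)c1[O] | intermediate
16 | abruquinone B, 2,3-dimethoxy-5-[(3S)-6,7,8-trimethoxychroman-3-yl]cyclohexa-2,5-diene-1,4-dione | COC1=C(OC)C(=O)C([C@H]2COc3c(cc(OC)c(OC)c3OC)C2)=CC1=O | target

## Step count

Total step count: 10. Longest linear sequence: 10 (from 1; compounds 4 and 11 are bought).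

## Three steps most likely to fail

**Step 10.**
- What may go wrong: the enynylketene may leak into the five-membered closure. Hydrogen transfer within the diradical may be inefficient and lead to oligomerisation. Prolonged heating of the finished quinone may erode C3 through quinone/quinone-methide tautomerism.
- Fallback: this is the all-pericyclic alkenyl variant. It sets out from 9, closes the same ring last and returns at 16. Takai olefination of 9 (CHI3, CrCl2, THF, 0 °C) should give (3S)-3-[(E)-2-iodoethenyl]-6,7,8-trimethoxychroman F1. Iodine–lithium exchange (t-BuLi, 2 equiv, Et2O, −78 °C) gives (E)-2-[(3S)-6,7,8-trimethoxychroman-3-yl]ethenyllithium F2. This adds to 11 at −78 °C to give 4-hydroxy-2,3-dimethoxy-4-{(E)-2-[(3S)-6,7,8-trimethoxychroman-3-yl]ethenyl}cyclobut-2-en-1-one F3. Heating in toluene (110 °C) triggers 4π opening, 6π electrocyclisation and tautomerisation, with no diradical involved, to 2,3-dimethoxy-5-[(3S)-6,7,8-trimethoxychroman-3-yl]benzene-1,4-diol F4. Ag2O (Et2O, rt) oxidises F4 to 16, so the quinone never sees heat.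

**Step 5.**
- What may go wrong: facial selectivity on the cyclic 2H-chromene acid may be poor, or turnover may be slow with the very electron-rich substrate.
- Fallback: this replaces asymmetric catalysis with a classical resolution, sets out from 6 and returns at 7. Hydrogenation over Pd/C (H2, 1 bar, EtOAc) gives rac-6,7,8-trimethoxychroman-3-carboxylic acid F5. Treatment with 1-phenylethylamine (the one antipode that gives the less soluble salt with the (3R)-acid) in hot EtOH and fractional crystallisation should deposit 1-phenylethylammonium (3R)-6,7,8-trimethoxychroman-3-carboxylate F6. Meanwhile 1-phenylethylammonium (3S)-6,7,8-trimethoxychroman-3-carboxylate F7 stays in the liquor. Acidification of F6 (1 M HCl, EtOAc) returns 7.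

**Step 8.**
- What may go wrong: configuration at C3 may erode through enolisation or retro-oxa-Michael ring opening of the β-aryloxy aldehyde while it is made, handled and olefinated in the presence of zinc and phosphonium salts.
- Fallback: this avoids the aldehyde altogether by eliminating an enol phosphate of a methyl ketone. It sets out from 7 and returns at 12. CDI then MeNHOMe·HCl (CH2Cl2, rt) gives (3R)-N-methoxy-N-methyl-6,7,8-trimethoxychroman-3-carboxamide F8. MeMgBr (THF, 0 °C) gives 1-[(3R)-6,7,8-trimethoxychroman-3-yl]ethan-1-one F9. Kinetic deprotonation at the methyl group (LDA, THF, −78 °C) and trapping with ClP(O)(OEt)2 give diethyl 1-[(3R)-6,7,8-trimethoxychroman-3-yl]ethenyl phosphate F10, without placing charge on C3. Elimination with LDA (2.2 equiv, −78 °C → rt) and an aqueous quench give (3S)-3-ethynyl-6,7,8-trimethoxychroman F11, which also serves as a checkpoint for enantiopurity. n-BuLi (1.0 equiv, THF, −78 °C) converts F11 into 12 for the second half of step 9.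

## Further compounds

F1 | step 10 | (3S)-3-[(E)-2-iodoethenyl]-6,7,8-trimethoxychroman | I/C=C/[C@H]1COc2c(cc(OC)c(OC)c2OC)C1
F2 | step 10 | (E)-2-[(3S)-6,7,8-trimethoxychroman-3-yl]ethenyllithium | [Li]/C=C/[C@H]1COc2c(cc(OC)c(OC)c2OC)C1
F3 | step 10 | 4-hydroxy-2,3-dimethoxy-4-{(E)-2-[(3S)-6,7,8-trimethoxychroman-3-yl]ethenyl}cyclobut-2-en-1-one, both carbinol epimers | COC1=C(OC)C(O)(/C=C/[C@H]2COc3c(cc(OC)c(OC)c3OC)C2)C1=O
F4 | step 10 | 2,3-dimethoxy-5-[(3S)-6,7,8-trimethoxychroman-3-yl]benzene-1,4-diol | COc1c(O)cc([C@H]2COc3c(cc(OC)c(OC)c3OC)C2)c(O)c1OC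
F5 | step 5 | rac-6,7,8-trimethoxychroman-3-carboxylic acid | OC(=O)C1COc2c(cc(OC)c(OC)c2OC)C1
F6 | step 5 | 1-phenylethylammonium (3R)-6,7,8-trimethoxychroman-3-carboxylate (the SMILES of F6 and F7 omit the configuration of the amine) | [O-]C(=O)[C@H]1COc2c(cc(OC)c(OC)c2OC)C1.CC([NH3+])c1ccccc1
F7 | step 5 | 1-phenylethylammonium (3S)-6,7,8-trimethoxychroman-3-carboxylate | [O-]C(=O)[C@@H]1COc2c(cc(OC)c(OC)c2OC)C1.CC([NH3+])c1ccccc1
F8 | step 8 | (3R)-N-methoxy-N-methyl-6,7,8-trimethoxychroman-3-carboxamide | CON(C)C(=O)[C@H]1COc2c(cc(OC)c(OC)c2OC)C1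
F9 | step 8 | 1-[(3R)-6,7,8-trimethoxychroman-3-yl]ethan-1-one | CC(=O)[C@H]1COc2c(cc(OC)c(OC)c2OC)C1
F10 | step 8 | diethyl 1-[(3R)-6,7,8-trimethoxychroman-3-yl]ethenyl phosphate | C=C(OP(=O)(OCC)OCC)[C@H]1COc2c(cc(OC)c(OC)c2OC)C1
F11 | step 8 | (3S)-3-ethynyl-6,7,8-trimethoxychroman | C#C[C@H]1COc2c(cc(OC)c(OC)c2OC)C1
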